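**Retrosynthetic overview**
1. Target ⇐ O‑sulfation ⇐ hydroquinone ⇐ oxidative demethylation ⇐ Wittig methylenation of the cis‑fused decalone 37.
2. Key disconnection: the bond between the ring‑fusion quaternary carbon of ring A and the ethylene linker. It is made from α‑mesyloxy ketone 17 (fragment 1) and the organocerium from iodide 33 (fragment 2) by carbonyl 1,2‑addition followed by a stereoinvertive 1,2‑alkyl shift (semipinacol).
3. Fragment 1: ring A is cyclohexane‑1,3‑dione; ring B comes from Michael addition and an amino‑acid‑mediated aldol condensation that sets an angular acetoxy stereocentre. Birch reductive benzylation (arene from hydroquinone) and a hydroxyl‑directed hydrogenation follow.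
4. Fragment 2: ring C from 2‑methylpropanal and but‑3‑en‑2‑one; asymmetric conjugate addition, then aldol condensation closes ring D; conjugate vinylation with enol triflate reduction sets the quaternary centre and the trisubstituted alkene.
5. Ring order: A → B (fragment 1); C → D (fragment 2); the two bicycles are joined last.

Assumptions: the target is written as the free bis(hydrogen sulfate) as drawn (in practice handled as its disodium salt), and racemic 5‑chloro‑3‑methylpentan‑2‑one is taken as a catalogue chemical.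

Locants in the names of fragment 1 follow naphthalen‑1‑one numbering (C1 = ring A carbonyl or ketal carbon, C8a = angular carbon, C4a = ring‑fusion CH, C5 = quaternary benzylic‑bearing carbon, C6 = methyl‑bearing carbon).

**Route**

Step 1
Reactants: 1 hydroquinone (benzene‑1,4‑diol)
Product: 2 1,4‑dimethoxybenzene
Conditions: Me2SO4, K2CO3, acetone, reflux
Reagents that add atoms: dimethyl sulfate, COS(=O)(=O)OC
Why: Williamson O‑methylation of both phenols installs methyl ethers that survive every organometallic, reductive and acidic step until the oxidative unmasking in step 23.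

Step 2
Reactants: 2 1,4‑dimethoxybenzene
Product: 3 2‑(bromomethyl)‑1,4‑dimethoxybenzene
Conditions: (CH2O)n, 33% HBr in AcOH, rt, arene in excess
Reagents that add atoms: formaldehyde, C=O; hydrogen bromide, Br
Why: Blanc‑type bromomethylation (electrophilic aromatic substitution) of the activated arene, with excess arene limiting double substitution.

Step 3
Reactants: 4 cyclohexane‑1,3‑dione; 5 pent‑1‑en‑3‑one
Product: 6 2‑(3‑oxopentyl)cyclohexane‑1,3‑dione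
Conditions: Et3N (5 mol%), EtOAc, rt
Reagents that add atoms: none
Why: Michael addition of the acidic C2 of the 1,3‑dione to the vinyl ketone, with the dione in slight excess to suppress double addition.

Step 4
Reactants: 6 2‑(3‑oxopentyl)cyclohexane‑1,3‑dione
Product: 7 2,6‑dioxo‑1‑(3‑oxopentyl)cyclohexyl acetate
Conditions: Pb(OAc)4, benzene, rt
Reagents that add atoms: lead tetraacetate, CC(=O)O[Pb](OC(C)=O)(OC(C)=O)OC(C)=O
Why: α‑Acetoxylation of a 2‑alkyl‑1,3‑dione through its lead enolate occurs only at the doubly activated carbon and gives a prochiral triketone carrying the future leaving‑group oxygen.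

Step 5
Reactants: 7 2,6‑dioxo‑1‑(3‑oxopentyl)cyclohexyl acetate
Product: 8 (8aS)‑5‑methyl‑1,6‑dioxo‑1,2,3,4,6,7,8,8a‑octahydronaphthalen‑8a‑yl acetate
Conditions: D‑phenylalanine (1 equiv), (1R)‑(−)‑camphor‑10‑sulfonic acid (0.5 equiv), DMF, 70 °C
Reagents that add atoms: none
Why: Hajos–Parrish–Eder–Sauer–Wiechert‑type enamine aldol condensation closes ring B and differentiates the two enantiotopic ring carbonyls, setting the angular C8a centre; the sense is assumed to mirror that known for L‑phenylalanine with the 2‑methyl triketone.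

Step 6
Reactants: 8 (8aS)‑5‑methyl‑1,6‑dioxo‑1,2,3,4,6,7,8,8a‑octahydronaphthalen‑8a‑yl acetate
Product: 10 (8aS)‑1,1‑(ethylenedioxy)‑8a‑hydroxy‑5‑methyl‑1,2,3,4,8,8a‑hexahydronaphthalen‑6(7H)‑one, via acetoxy ketal 9 (not isolated)
Conditions: ethylene glycol, TsOH (cat.), benzene, reflux (Dean–Stark); then K2CO3, MeOH, rt
Reagents that add atoms: ethylene glycol, OCCO
Why: Ketalisation is chemoselective for the saturated C1 ketone over the enone (as with the Wieland–Miescher ketone), and methanolysis frees the angular hydroxyl, which must enter the next step as an alkoxide and not as an ester to avoid vinylogous β‑elimination.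

Step 7
Reactants: 10 (8aS)‑1,1‑(ethylenedioxy)‑8a‑hydroxy‑5‑methyl‑1,2,3,4,8,8a‑hexahydronaphthalen‑6(7H)‑one; 3 2‑(bromomethyl)‑1,4‑dimethoxybenzene
Product: 12 (4aR,5R,8aS)‑5‑[(2,5‑dimethoxyphenyl)methyl]‑1,1‑(ethylenedioxy)‑8a‑hydroxy‑5‑methylperhydronaphthalen‑6‑one, via dilithium enolate 11 (not isolated)
Conditions: n‑BuLi (1 equiv), THF, −78 °C; Li, NH3(l), t‑BuOH (1 equiv), −78 to −33 °C; isoprene; then 3, THF, −78 °C to rt
Reagents that add atoms: none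
Why: Birch reductive alkylation: axial protonation at C4a gives the trans‑fused lithium enolate, and the benzylic bromide then attacks C5 on the face opposite the axial C8a–O bond, setting C4a (H trans to the angular oxygen) and the quaternary C5 (arylmethyl cis to H‑4a).

Step 8
Reactants: 12 (4aR,5R,8aS)‑5‑[(2,5‑dimethoxyphenyl)methyl]‑1,1‑(ethylenedioxy)‑8a‑hydroxy‑5‑methylperhydronaphthalen‑6‑one
Product: 13 (4aR,5R,8aS)‑5‑[(2,5‑dimethoxyphenyl)methyl]‑1,1‑(ethylenedioxy)‑8a‑hydroxy‑5‑methyl‑1,2,3,4,4a,5,8,8a‑octahydronaphthalen‑6‑yl trifluoromethanesulfonate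
Conditions: KHMDS (2.2 equiv), THF, −78 °C; PhNTf2, −78 to 0 °C
Reagents that add atoms: N‑phenylbis(trifluoromethanesulfonimide), O=S(=O)(N(c1ccccc1)S(=O)(=O)C(F)(F)F)C(F)(F)F
Why: Enolisation is possible only toward C7 because C5 is quaternary, and O‑triflation of the potassium enolate gives the enol triflate while the hindered tertiary alkoxide stays unsulfonylated.

Step 9
Reactants: 13 (4aR,5R,8aS)‑5‑[(2,5‑dimethoxyphenyl)methyl]‑1,1‑(ethylenedioxy)‑8a‑hydroxy‑5‑methyl‑1,2,3,4,4a,5,8,8a‑octahydronaphthalen‑6‑yl trifluoromethanesulfonate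
Product: 14 (4aR,5R,8aS)‑5‑[(2,5‑dimethoxyphenyl)methyl]‑1,1‑(ethylenedioxy)‑5,6‑dimethyl‑1,2,3,4,4a,5,8,8a‑octahydronaphthalen‑8a‑ol
Conditions: MeMgBr (3 equiv), Fe(acac)3 (5 mol%), THF/NMP, −20 to 0 °C
Reagents that add atoms: methylmagnesium bromide, C[Mg]Br
Why: Iron‑catalysed Kumada‑type cross‑coupling of the alkenyl triflate introduces the C6 methyl as a C6=C7 alkene, one extra equivalent of Grignard reagent being spent on the free hydroxyl.

Step 10
Reactants: 14 (4aR,5R,8aS)‑5‑[(2,5‑dimethoxyphenyl)methyl]‑1,1‑(ethylenedioxy)‑5,6‑dimethyl‑1,2,3,4,4a,5,8,8a‑octahydronaphthalen‑8a‑ol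
Product: 15 (4aR,5S,6S,8aS)‑5‑[(2,5‑dimethoxyphenyl)methyl]‑1,1‑(ethylenedioxy)‑5,6‑dimethylperhydronaphthalen‑8a‑ol
Conditions: [Ir(cod)(PCy3)(py)]PF6 (5 mol%), H2 (1 atm), CH2Cl2, rt
Reagents that add atoms: none
Why: Hydroxyl‑directed homogeneous hydrogenation: the cationic iridium complex binds the homoallylic tertiary C8a–OH and delivers H2 to that face of the C6=C7 alkene, overriding the steric bias of the axial C5 methyl and setting C6 with its methyl cis to the arylmethyl group.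

Step 11
Reactants: 15 (4aR,5S,6S,8aS)‑5‑[(2,5‑dimethoxyphenyl)methyl]‑1,1‑(ethylenedioxy)‑5,6‑dimethylperhydronaphthalen‑8a‑ol
Product: 16 (4aR,5S,6S,8aS)‑5‑[(2,5‑dimethoxyphenyl)methyl]‑8a‑hydroxy‑5,6‑dimethylperhydronaphthalen‑1‑one
Conditions: 1 M HCl, THF, rt
Reagents that add atoms: water, O
Why: Acid‑catalysed ketal hydrolysis unmasks the C1 ketone; the dioxolane is the only acid‑labile group present.

Step 12
Reactants: 16 (4aR,5S,6S,8aS)‑5‑[(2,5‑dimethoxyphenyl)methyl]‑8a‑hydroxy‑5,6‑dimethylperhydronaphthalen‑1‑one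
Product: 17 (4aR,5S,6S,8aS)‑5‑[(2,5‑dimethoxyphenyl)methyl]‑5,6‑dimethyl‑1‑oxoperhydronaphthalen‑8a‑yl methanesulfonate
Conditions: MsCl, Et3N, CH2Cl2, −10 °C
Reagents that add atoms: methanesulfonyl chloride, CS(=O)(=O)Cl
Why: Mesylation through sulfene works on the hindered tertiary alcohol with retention at C8a, and the adjacent carbonyl disfavours ionisation so the axial mesylate can be handled cold.

Step 13
Reactants: 18 2‑methylpropanal; 19 but‑3‑en‑2‑one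
Product: 20 4,4‑dimethylcyclohex‑2‑en‑1‑one
Conditions: H2SO4 (cat.), toluene, reflux (Dean–Stark)
Reagents that add atoms: none
Why: Acid‑catalysed Robinson‑type annulation (Michael addition of the aldehyde enol, then aldol condensation) builds ring C with its gem‑dimethyl group.

Step 14
Reactants: 21 5‑chloro‑3‑methylpentan‑2‑one
Product: 22 2‑(4‑chlorobutan‑2‑yl)‑2‑methyl‑1,3‑dioxolane
Conditions: ethylene glycol, TsOH (cat.), benzene, reflux (Dean–Stark)
Reagents that add atoms: ethylene glycol, OCCO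
Why: Ketal protection of the methyl ketone allows the chloride to be converted into an organometallic reagent.

Step 15
Reactants: 22 2‑(4‑chlorobutan‑2‑yl)‑2‑methyl‑1,3‑dioxolane; 20 4,4‑dimethylcyclohex‑2‑en‑1‑one
Product: 25 (3R)‑4,4‑dimethyl‑3‑[3‑(2‑methyl‑1,3‑dioxolan‑2‑yl)butyl]cyclohexan‑1‑one, via Grignard reagent 23 (not isolated), via dialkylzinc 24 (not isolated)
Conditions: Mg, THF, 45 °C; ZnCl2 (0.5 equiv), then 1,4‑dioxane and filtration; Cu(OTf)2 (2 mol%), (S,R,R)‑binaphthyl bis(1‑phenylethyl)phosphoramidite (4 mol%), toluene, −30 °C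
Reagents that add atoms: none
Why: Copper‑catalysed enantioselective conjugate addition of a dialkylzinc: the chiral phosphoramidite–copper complex selects one enone face and sets C3, the future ring‑fusion CH of fragment 2, while the side‑chain methyl centre is left as a mixture because it is equilibrated in step 16.

Step 16
Reactants: 25 (3R)‑4,4‑dimethyl‑3‑[3‑(2‑methyl‑1,3‑dioxolan‑2‑yl)butyl]cyclohexan‑1‑one
Product: 27 (4aS,7S)‑4,4,7,8‑tetramethyl‑3,4,4a,5,6,7‑hexahydronaphthalen‑1(2H)‑one, via diketone 26 (not isolated)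
Conditions: 2 M HCl, THF, rt; then KOH, MeOH, 65 °C
Reagents that add atoms: none
Why: Ketal hydrolysis followed by intramolecular aldol condensation (the ring ketone α‑carbon onto the methyl ketone, six‑membered) closes ring D; under these equilibrating conditions the γ‑centre C7 settles with its methyl pseudo‑axial, trans to H‑4a, to avoid allylic 1,2‑strain with the C8 methyl.

Step 17
Reactants: 27 (4aS,7S)‑4,4,7,8‑tetramethyl‑3,4,4a,5,6,7‑hexahydronaphthalen‑1(2H)‑one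
Product: 29 (4aS,7S,8R)‑8‑ethenyl‑4,4,7,8‑tetramethyl‑2,3,4,4a,5,6,7,8‑octahydronaphthalen‑1‑yl trifluoromethanesulfonate, via magnesium enolate 28 (not isolated)
Conditions: vinylMgBr (4 equiv), CuI (2 equiv), THF, −78 to −20 °C; then PhNTf2, −78 °C to rt
Reagents that add atoms: vinylmagnesium bromide, C=C[Mg]Br; N‑phenylbis(trifluoromethanesulfonimide), O=S(=O)(N(c1ccccc1)S(=O)(=O)C(F)(F)F)C(F)(F)F
Why: Cuprate 1,4‑addition to the s‑cis enone occurs axially and anti to the pseudo‑axial C7 methyl, creating the quaternary C8 with vinyl trans to that methyl, and triflation of the regiodefined enolate fixes the position of the ring C double bond.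

Step 18
Reactants: 29 (4aS,7S,8R)‑8‑ethenyl‑4,4,7,8‑tetramethyl‑2,3,4,4a,5,6,7,8‑octahydronaphthalen‑1‑yl trifluoromethanesulfonate
Product: 30 (1R,2S,4aS)‑1‑ethenyl‑1,2,5,5‑tetramethyl‑1,2,3,4,4a,5,6,7‑octahydronaphthalene
Conditions: Pd(OAc)2 (5 mol%), PPh3 (10 mol%), HCO2H, Bu3N, DMF, 60 °C
Reagents that add atoms: none
Why: Palladium‑catalysed formate reduction of the enol triflate (oxidative addition, hydride transfer, reductive elimination) gives the trisubstituted alkene without touching any stereocentre.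

Step 19
Reactants: 30 (1R,2S,4aS)‑1‑ethenyl‑1,2,5,5‑tetramethyl‑1,2,3,4,4a,5,6,7‑octahydronaphthalene
Product: 32 2‑[(1R,2S,4aS)‑1,2,5,5‑tetramethyl‑1,2,3,4,4a,5,6,7‑octahydronaphthalen‑1‑yl]ethan‑1‑ol, via alkylborane 31 (not isolated)
Conditions: 9‑BBN, THF, 0 to 60 °C; then NaOH, H2O2, 0 °C
Reagents that add atoms: hydrogen peroxide, OO
Why: Anti‑Markovnikov hydroboration–oxidation with the bulky borane is selective for the monosubstituted vinyl group over the hindered trisubstituted ring alkene.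

Step 20
Reactants: 32 2‑[(1R,2S,4aS)‑1,2,5,5‑tetramethyl‑1,2,3,4,4a,5,6,7‑octahydronaphthalen‑1‑yl]ethan‑1‑ol
Product: 33 (1R,2S,4aS)‑1‑(2‑iodoethyl)‑1,2,5,5‑tetramethyl‑1,2,3,4,4a,5,6,7‑octahydronaphthalene
Conditions: I2, PPh3, imidazole, CH2Cl2, 0 °C to rt
Reagents that add atoms: iodine, II
Why: Appel‑type iodination converts the primary alcohol into the iodide by SN2 displacement of the oxyphosphonium group.

Step 21
Reactants: 33 (1R,2S,4aS)‑1‑(2‑iodoethyl)‑1,2,5,5‑tetramethyl‑1,2,3,4,4a,5,6,7‑octahydronaphthalene; 17 (4aR,5S,6S,8aS)‑5‑[(2,5‑dimethoxyphenyl)methyl]‑5,6‑dimethyl‑1‑oxoperhydronaphthalen‑8a‑yl methanesulfonate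
Product: 37 (4aR,5S,6S,8aR)‑5‑[(2,5‑dimethoxyphenyl)methyl]‑5,6‑dimethyl‑8a‑{2‑[(1R,2S,4aS)‑1,2,5,5‑tetramethyl‑1,2,3,4,4a,5,6,7‑octahydronaphthalen‑1‑yl]ethyl}perhydronaphthalen‑1‑one, via alkyllithium 34 (not isolated), via alkylcerium dichloride 35 (not isolated), via cerium alkoxide 36 (not isolated)
Conditions: 33, t‑BuLi (2.1 equiv), Et2O, −78 °C; CeCl3, THF, −78 °C; then 17, −78 °C to rt
Reagents that add atoms: none
Why: Proposed new method: a fragment coupling in which an organocerium adds to a ring‑fusion tertiary α‑mesyloxy ketone and the adduct undergoes a stereoinvertive 1,2‑alkyl (semipinacol) shift in the same flask; the reagent attacks C1 axially, anti to the axial C8a–OMs bond (Felkin–Anh, trans‑diaxial), so the new chain is antiperiplanar to the leaving group and migrates to C8a with inversion as the alkoxide expels mesylate, giving the cis‑fused α‑quaternary ketone; the closest known reaction types are the Tiffeneau‑type semipinacol rearrangement of Grignard adducts of α‑halo ketones and the tandem organoaluminium addition/1,2‑shift of secondary α‑mesyloxy ketones.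

Step 22
Reactants: 37 (4aR,5S,6S,8aR)‑5‑[(2,5‑dimethoxyphenyl)methyl]‑5,6‑dimethyl‑8a‑{2‑[(1R,2S,4aS)‑1,2,5,5‑tetramethyl‑1,2,3,4,4a,5,6,7‑octahydronaphthalen‑1‑yl]ethyl}perhydronaphthalen‑1‑one
Product: 38 2‑{[(1S,2S,4aR,8aR)‑1,2‑dimethyl‑5‑methylidene‑4a‑{2‑[(1R,2S,4aS)‑1,2,5,5‑tetramethyl‑1,2,3,4,4a,5,6,7‑octahydronaphthalen‑1‑yl]ethyl}decahydronaphthalen‑1‑yl]methyl}‑1,4‑dimethoxybenzene
Conditions: Ph3PCH3Br, KOtBu, toluene, 100 °C
Reagents that add atoms: methyltriphenylphosphonium bromide, C[P+](c1ccccc1)(c1ccccc1)c1ccccc1.[Br-]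
Why: Wittig methylenation with the non‑stabilised ylide at elevated temperature converts even this α‑quaternary ketone, and no epimerisable centre flanks the carbonyl.

Step 23
Reactants: 38 2‑{[(1S,2S,4aR,8aR)‑1,2‑dimethyl‑5‑methylidene‑4a‑{2‑[(1R,2S,4aS)‑1,2,5,5‑tetramethyl‑1,2,3,4,4a,5,6,7‑octahydronaphthalen‑1‑yl]ethyl}decahydronaphthalen‑1‑yl]methyl}‑1,4‑dimethoxybenzene
Product: 40 2‑{[(1S,2S,4aR,8aR)‑1,2‑dimethyl‑5‑methylidene‑4a‑{2‑[(1R,2S,4aS)‑1,2,5,5‑tetramethyl‑1,2,3,4,4a,5,6,7‑octahydronaphthalen‑1‑yl]ethyl}decahydronaphthalen‑1‑yl]methyl}benzene‑1,4‑diol, via quinone 39 (not isolated)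
Conditions: (NH4)2Ce(NO3)6, MeCN/H2O, 0 °C; then Na2S2O4, H2O/Et2O, rt
Reagents that add atoms: water, O
Why: Oxidative demethylation of the 1,4‑dimethoxyarene by single‑electron oxidation gives the p‑quinone (oxygens from water) without attacking the isolated alkenes, and dithionite reduces it to the hydroquinone in the same work‑up.

Step 24
Reactants: 40 2‑{[(1S,2S,4aR,8aR)‑1,2‑dimethyl‑5‑methylidene‑4a‑{2‑[(1R,2S,4aS)‑1,2,5,5‑tetramethyl‑1,2,3,4,4a,5,6,7‑octahydronaphthalen‑1‑yl]ethyl}decahydronaphthalen‑1‑yl]methyl}benzene‑1,4‑diol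
Product: 41 2‑{[(1S,2S,4aR,8aR)‑1,2‑dimethyl‑5‑methylidene‑4a‑{2‑[(1R,2S,4aS)‑1,2,5,5‑tetramethyl‑1,2,3,4,4a,5,6,7‑octahydronaphthalen‑1‑yl]ethyl}decahydronaphthalen‑1‑yl]methyl}benzene‑1,4‑diyl bis(hydrogen sulfate) (CNP0439949.2)
Conditions: SO3·pyridine (6 equiv), pyridine, 50 °C; then H+ ion‑exchange resin
Reagents that add atoms: sulfur trioxide–pyridine, [O-]S(=O)(=O)[n+]1ccccc1
Why: O‑Sulfation of both phenols with the mild SO3 donor proceeds under non‑acidic conditions that preserve the exocyclic and trisubstituted alkenes and all stereocentres.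

**Compound list**

1 | hydroquinone (benzene‑1,4‑diol) | Oc1ccc(O)cc1 | starting material
2 | 1,4‑dimethoxybenzene | COc1ccc(OC)cc1 | intermediate
3 | 2‑(bromomethyl)‑1,4‑dimethoxybenzene | COc1ccc(OC)c(CBr)c1 | intermediate
4 | cyclohexane‑1,3‑dione | O=C1CCCC(=O)C1 | starting material
5 | pent‑1‑en‑3‑one | CCC(=O)C=C | starting material
6 | 2‑(3‑oxopentyl)cyclohexane‑1,3‑dione | CCC(=O)CCC1C(=O)CCCC1=O | intermediate
7 | 2,6‑dioxo‑1‑(3‑oxopentyl)cyclohexyl acetate | CCC(=O)CCC1(OC(C)=O)C(=O)CCCC1=O | intermediate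
8 | (8aS)‑5‑methyl‑1,6‑dioxo‑1,2,3,4,6,7,8,8a‑octahydronaphthalen‑8a‑yl acetate | CC1=C2CCCC(=O)[C@]2(OC(C)=O)CCC1=O | intermediate
9 | (8aS)‑1,1‑(ethylenedioxy)‑5‑methyl‑6‑oxo‑1,2,3,4,6,7,8,8a‑octahydronaphthalen‑8a‑yl acetate (not isolated) | CC1=C2CCCC3(OCCO3)[C@]2(OC(C)=O)CCC1=O | intermediate
10 | (8aS)‑1,1‑(ethylenedioxy)‑8a‑hydroxy‑5‑methyl‑1,2,3,4,8,8a‑hexahydronaphthalen‑6(7H)‑one | CC1=C2CCCC3(OCCO3)[C@]2(O)CCC1=O | intermediate
11 | dilithium C8a‑alkoxide C6‑enolate of the trans‑fused (4aR,8aS) conjugate‑reduction product of 10 (not isolated) | C12(OCCO1)CCC[C@H]3[C@@]2(O[Li])CCC(O[Li])=C3C | intermediate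
12 | (4aR,5R,8aS)‑5‑[(2,5‑dimethoxyphenyl)methyl]‑1,1‑(ethylenedioxy)‑8a‑hydroxy‑5‑methylperhydronaphthalen‑6‑one | C12(OCCO1)CCC[C@H]3[C@@]2(O)CCC(=O)[C@]3(C)Cc1cc(OC)ccc1OC | intermediate
13 | (4aR,5R,8aS)‑5‑[(2,5‑dimethoxyphenyl)methyl]‑1,1‑(ethylenedioxy)‑8a‑hydroxy‑5‑methyl‑1,2,3,4,4a,5,8,8a‑octahydronaphthalen‑6‑yl trifluoromethanesulfonate | C12(OCCO1)CCC[C@H]3[C@@]2(O)CC=C(OS(=O)(=O)C(F)(F)F)[C@]3(C)Cc1cc(OC)ccc1OC | intermediate
14 | (4aR,5R,8aS)‑5‑[(2,5‑dimethoxyphenyl)methyl]‑1,1‑(ethylenedioxy)‑5,6‑dimethyl‑1,2,3,4,4a,5,8,8a‑octahydronaphthalen‑8a‑ol | C12(OCCO1)CCC[C@H]3[C@@]2(O)CC=C(C)[C@]3(C)Cc1cc(OC)ccc1OC | intermediate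
15 | (4aR,5S,6S,8aS)‑5‑[(2,5‑dimethoxyphenyl)methyl]‑1,1‑(ethylenedioxy)‑5,6‑dimethylperhydronaphthalen‑8a‑ol | C12(OCCO1)CCC[C@H]3[C@@]2(O)CC[C@H](C)[C@]3(C)Cc1cc(OC)ccc1OC | intermediate
16 | (4aR,5S,6S,8aS)‑5‑[(2,5‑dimethoxyphenyl)methyl]‑8a‑hydroxy‑5,6‑dimethylperhydronaphthalen‑1‑one | O=C1CCC[C@H]2[C@@]1(O)CC[C@H](C)[C@]2(C)Cc1cc(OC)ccc1OC | intermediate
17 | (4aR,5S,6S,8aS)‑5‑[(2,5‑dimethoxyphenyl)methyl]‑5,6‑dimethyl‑1‑oxoperhydronaphthalen‑8a‑yl methanesulfonate | O=C1CCC[C@H]2[C@@]1(OS(C)(=O)=O)CC[C@H](C)[C@]2(C)Cc1cc(OC)ccc1OC | intermediate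
18 | 2‑methylpropanal | CC(C)C=O | starting material
19 | but‑3‑en‑2‑one | CC(=O)C=C | starting material
20 | 4,4‑dimethylcyclohex‑2‑en‑1‑one | CC1(C)CCC(=O)C=C1 | intermediate
21 | 5‑chloro‑3‑methylpentan‑2‑one (racemic) | CC(=O)C(C)CCCl | starting material
22 | 2‑(4‑chlorobutan‑2‑yl)‑2‑methyl‑1,3‑dioxolane | CC(CCCl)C1(C)OCCO1 | intermediate
23 | [3‑(2‑methyl‑1,3‑dioxolan‑2‑yl)butyl]magnesium chloride (not isolated) | CC(CC[Mg]Cl)C1(C)OCCO1 | intermediate
24 | bis[3‑(2‑methyl‑1,3‑dioxolan‑2‑yl)butyl]zinc (not isolated) | CC(CC[Zn]CCC(C)C1(C)OCCO1)C1(C)OCCO1 | intermediate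
25 | (3R)‑4,4‑dimethyl‑3‑[3‑(2‑methyl‑1,3‑dioxolan‑2‑yl)butyl]cyclohexan‑1‑one (both epimers at the butyl C3) | O=C1CCC(C)(C)[C@H](CCC(C)C2(C)OCCO2)C1 | intermediate
26 | (3R)‑4,4‑dimethyl‑3‑(3‑methyl‑4‑oxopentyl)cyclohexan‑1‑one (not isolated) | O=C1CCC(C)(C)[C@H](CCC(C)C(C)=O)C1 | intermediate
27 | (4aS,7S)‑4,4,7,8‑tetramethyl‑3,4,4a,5,6,7‑hexahydronaphthalen‑1(2H)‑one | O=C1CCC(C)(C)[C@@H]2CC[C@H](C)C(C)=C12 | intermediate
28 | bromomagnesium (4aS,7S,8R)‑8‑ethenyl‑4,4,7,8‑tetramethyl‑2,3,4,4a,5,6,7,8‑octahydronaphthalen‑1‑olate (not isolated) | C=C[C@@]1(C)C2=C(O[Mg]Br)CCC(C)(C)[C@@H]2CC[C@@H]1C | intermediate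
29 | (4aS,7S,8R)‑8‑ethenyl‑4,4,7,8‑tetramethyl‑2,3,4,4a,5,6,7,8‑octahydronaphthalen‑1‑yl trifluoromethanesulfonate | C=C[C@@]1(C)C2=C(OS(=O)(=O)C(F)(F)F)CCC(C)(C)[C@@H]2CC[C@@H]1C | intermediate
30 | (1R,2S,4aS)‑1‑ethenyl‑1,2,5,5‑tetramethyl‑1,2,3,4,4a,5,6,7‑octahydronaphthalene | C=C[C@@]1(C)C2=CCCC(C)(C)[C@@H]2CC[C@@H]1C | intermediate
31 | 9‑{2‑[(1R,2S,4aS)‑1,2,5,5‑tetramethyl‑1,2,3,4,4a,5,6,7‑octahydronaphthalen‑1‑yl]ethyl}‑9‑borabicyclo[3.3.1]nonane (not isolated) | B1(CC[C@@]2(C)C3=CCCC(C)(C)[C@@H]3CC[C@@H]2C)C2CCCC1CCC2 | intermediate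
32 | 2‑[(1R,2S,4aS)‑1,2,5,5‑tetramethyl‑1,2,3,4,4a,5,6,7‑octahydronaphthalen‑1‑yl]ethan‑1‑ol | OCC[C@@]1(C)C2=CCCC(C)(C)[C@@H]2CC[C@@H]1C | intermediate
33 | (1R,2S,4aS)‑1‑(2‑iodoethyl)‑1,2,5,5‑tetramethyl‑1,2,3,4,4a,5,6,7‑octahydronaphthalene | ICC[C@@]1(C)C2=CCCC(C)(C)[C@@H]2CC[C@@H]1C | intermediate
34 | {2‑[(1R,2S,4aS)‑1,2,5,5‑tetramethyl‑1,2,3,4,4a,5,6,7‑octahydronaphthalen‑1‑yl]ethyl}lithium (not isolated) | [Li]CC[C@@]1(C)C2=CCCC(C)(C)[C@@H]2CC[C@@H]1C | intermediate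
35 | dichloro{2‑[(1R,2S,4aS)‑1,2,5,5‑tetramethyl‑1,2,3,4,4a,5,6,7‑octahydronaphthalen‑1‑yl]ethyl}cerium (not isolated) | Cl[Ce](Cl)CC[C@@]1(C)C2=CCCC(C)(C)[C@@H]2CC[C@@H]1C | intermediate
36 | dichlorocerium alkoxide of the 1,2‑adduct of 35 to 17: C1 carries the new chain axial and trans to the C8a mesylate (not isolated) | Cl[Ce](Cl)O[C@]1(CC[C@@]2(C)C3=CCCC(C)(C)[C@@H]3CC[C@@H]2C)CCC[C@H]2[C@@]1(OS(C)(=O)=O)CC[C@H](C)[C@]2(C)Cc1cc(OC)ccc1OC | intermediate
37 | (4aR,5S,6S,8aR)‑5‑[(2,5‑dimethoxyphenyl)methyl]‑5,6‑dimethyl‑8a‑{2‑[(1R,2S,4aS)‑1,2,5,5‑tetramethyl‑1,2,3,4,4a,5,6,7‑octahydronaphthalen‑1‑yl]ethyl}perhydronaphthalen‑1‑one | O=C1CCC[C@H]2[C@]1(CC[C@@]1(C)C3=CCCC(C)(C)[C@@H]3CC[C@@H]1C)CC[C@H](C)[C@]2(C)Cc1cc(OC)ccc1OC | intermediate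
38 | 2‑{[(1S,2S,4aR,8aR)‑1,2‑dimethyl‑5‑methylidene‑4a‑{2‑[(1R,2S,4aS)‑1,2,5,5‑tetramethyl‑1,2,3,4,4a,5,6,7‑octahydronaphthalen‑1‑yl]ethyl}decahydronaphthalen‑1‑yl]methyl}‑1,4‑dimethoxybenzene | C=C1CCC[C@H]2[C@]1(CC[C@@]1(C)C3=CCCC(C)(C)[C@@H]3CC[C@@H]1C)CC[C@H](C)[C@]2(C)Cc1cc(OC)ccc1OC | intermediate
39 | 2‑{[(1S,2S,4aR,8aR)‑1,2‑dimethyl‑5‑methylidene‑4a‑{2‑[(1R,2S,4aS)‑1,2,5,5‑tetramethyl‑1,2,3,4,4a,5,6,7‑octahydronaphthalen‑1‑yl]ethyl}decahydronaphthalen‑1‑yl]methyl}cyclohexa‑2,5‑diene‑1,4‑dione (not isolated) | C=C1CCC[C@H]2[C@]1(CC[C@@]1(C)C3=CCCC(C)(C)[C@@H]3CC[C@@H]1C)CC[C@H](C)[C@]2(C)CC1=CC(=O)C=CC1=O | intermediate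
40 | 2‑{[(1S,2S,4aR,8aR)‑1,2‑dimethyl‑5‑methylidene‑4a‑{2‑[(1R,2S,4aS)‑1,2,5,5‑tetramethyl‑1,2,3,4,4a,5,6,7‑octahydronaphthalen‑1‑yl]ethyl}decahydronaphthalen‑1‑yl]methyl}benzene‑1,4‑diol | C=C1CCC[C@H]2[C@]1(CC[C@@]1(C)C3=CCCC(C)(C)[C@@H]3CC[C@@H]1C)CC[C@H](C)[C@]2(C)Cc1cc(O)ccc1O | intermediate
41 | 2‑{[(1S,2S,4aR,8aR)‑1,2‑dimethyl‑5‑methylidene‑4a‑{2‑[(1R,2S,4aS)‑1,2,5,5‑tetramethyl‑1,2,3,4,4a,5,6,7‑octahydronaphthalen‑1‑yl]ethyl}decahydronaphthalen‑1‑yl]methyl}benzene‑1,4‑diyl bis(hydrogen sulfate) | C=C1CCC[C@H]2[C@]1(CC[C@@]1(C)C3=CCCC(C)(C)[C@@H]3CC[C@@H]1C)CC[C@H](C)[C@]2(C)Cc1cc(OS(=O)(=O)O)ccc1OS(=O)(=O)O | target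

**Totals**
Total step count: 24. Longest linear sequence: 14 steps (steps 3–12, then 21–24, from cyclohexane‑1,3‑dione).

**Three steps most likely to fail, each with a fallback**

Step 21 (the proposed new coupling). The risks are attack of the organometallic on the sulfonate or on an α‑proton, and elimination of the tertiary mesylate before addition. The fallback uses known reactions, sets out from mesylate 17 and returns at ketone 37. SmI2 in THF/MeOH at −78 °C removes the α‑sulfonyloxy group and gives the deoxygenated decalone (4aS,5S,6S)‑5‑[(2,5‑dimethoxyphenyl)methyl]‑5,6‑dimethylperhydronaphthalen‑1‑one F1 as both ring‑fusion epimers, which converge. Its thermodynamic, more substituted potassium enolate (KH, THF) is then alkylated at the ring‑fusion carbon with iodide 33 in the presence of DMPU. Angular alkylation of 1‑decalone enolates is known to favour the cis‑fused product, so this gives 37 by direct C‑alkylation, without any 1,2‑shift.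

Step 5 (amino‑acid‑mediated cyclisation of a triketone that carries an angular acetoxy group; this substituent has not been tested in the reaction, and enantioselectivity or acetate stability may be poor). The fallback sets out from triketone 7 and returns at 8. Cyclodehydration with pyrrolidine/AcOH at rt gives the racemate, that is 8 together with its mirror image (8aR)‑5‑methyl‑1,6‑dioxo‑1,2,3,4,6,7,8,8a‑octahydronaphthalen‑8a‑yl acetate F2. F2 is removed by preparative chromatography on a chiral stationary phase, and the route continues from 8.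

Step 17 (vinyl cuprate addition to a tetrasubstituted, β,β‑disubstituted enone; the reaction may stall for steric reasons). The fallback sets out from enone 27 and returns at alcohol 32. Mukaiyama–Michael addition of 1‑[tert‑butyl(dimethyl)silyloxy]‑1‑methoxyethene (TBSOTf cat., CH2Cl2, −78 °C) gives the silyl enol ether methyl 2‑[(1R,2S,4aS)‑8‑{[tert‑butyl(dimethyl)silyl]oxy}‑1,2,5,5‑tetramethyl‑1,2,3,4,4a,5,6,7‑octahydronaphthalen‑1‑yl]acetate F3, with the same axial approach anti to the C7 methyl. MeLi followed by PhNTf2 converts it into the enol triflate methyl 2‑[(1R,2S,4aS)‑1,2,5,5‑tetramethyl‑8‑(trifluoromethanesulfonyloxy)‑1,2,3,4,4a,5,6,7‑octahydronaphthalen‑1‑yl]acetate F4. Pd(OAc)2/PPh3/HCO2H/Bu3N reduces this to the ester methyl 2‑[(1R,2S,4aS)‑1,2,5,5‑tetramethyl‑1,2,3,4,4a,5,6,7‑octahydronaphthalen‑1‑yl]acetate F5, and LiAlH4 reduction gives 32.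

**Further compounds**
F1 | step 21 | (4aS,5S,6S)‑5‑[(2,5‑dimethoxyphenyl)methyl]‑5,6‑dimethylperhydronaphthalen‑1‑one (both C8a epimers) | O=C1CCC[C@H]2C1CC[C@H](C)[C@]2(C)Cc1cc(OC)ccc1OC
F2 | step 5 | (8aR)‑5‑methyl‑1,6‑dioxo‑1,2,3,4,6,7,8,8a‑octahydronaphthalen‑8a‑yl acetate | CC1=C2CCCC(=O)[C@@]2(OC(C)=O)CCC1=O
F3 | step 17 | methyl 2‑[(1R,2S,4aS)‑8‑{[tert‑butyl(dimethyl)silyl]oxy}‑1,2,5,5‑tetramethyl‑1,2,3,4,4a,5,6,7‑octahydronaphthalen‑1‑yl]acetate | COC(=O)C[C@@]1(C)C2=C(O[Si](C)(C)C(C)(C)C)CCC(C)(C)[C@@H]2CC[C@@H]1C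
F4 | step 17 | methyl 2‑[(1R,2S,4aS)‑1,2,5,5‑tetramethyl‑8‑(trifluoromethanesulfonyloxy)‑1,2,3,4,4a,5,6,7‑octahydronaphthalen‑1‑yl]acetate | COC(=O)C[C@@]1(C)C2=C(OS(=O)(=O)C(F)(F)F)CCC(C)(C)[C@@H]2CC[C@@H]1C
F5 | step 17 | methyl 2‑[(1R,2S,4aS)‑1,2,5,5‑tetramethyl‑1,2,3,4,4a,5,6,7‑octahydronaphthalen‑1‑yl]acetate | COC(=O)C[C@@]1(C)C2=CCCC(C)(C)[C@@H]2CC[C@@H]1C
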